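**Retrosynthetic overview**
1. Target ⇐ phenol desilylation ⇐ tigloylation of O10 ⇐ transannular Evans–Tishchenko reaction of a 6-hydroxy-10-enone with a silyl-protected 4-hydroxybenzaldehyde (sets C10 and puts the aroyl group on O6 in one step).
2. 6-Hydroxy enone ⇐ 6,10-oxa-bridged ketal ⇐ intramolecular vinylogous Mukaiyama aldol (C6–C7): a formal [4+3] annulation of a C4 alkoxydiene across C1/C6 of a cyclopentene carbaldehyde, with no olefin metathesis.
3. C1–C10 bond and quaternary centre ⇐ copper-catalysed conjugate addition of an α-metalated 1-ethoxy-3-methylbutadiene (acyl anion and dienolate in one reagent) to the enal.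
4. Cyclopentene carbaldehyde ⇐ ozonolysis and aldol condensation (ring contraction) of (S)-terpinen-4-ol, whose carbinol carbon becomes C4 and steers all later stereocentres.
5. Ring order: five-membered ring first (steps 1–2), seven-membered ring second (steps 3–4).

Assumption: commercial (S)-(+)-terpinen-4-ol is used as the single enantiomer (a lot of lower ee is upgraded beforehand by preparative chiral chromatography).

Locants (daucane numbering): five-membered ring C1(CH3)–C2–C3–C4(OH, iPr)–C5(H); seven-membered ring C1–C5–C6–C7–C8(CH3)=C9–C10. α is the face of the C1 methyl group and H5 (cis ring fusion); β is the other face. Target: 1R,4R,5S,6R,10R.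

**Step 1**
Reactants: 1 (S)-(+)-terpinen-4-ol [(1S)-4-methyl-1-(propan-2-yl)cyclohex-3-en-1-ol]
Product: 3 (3S)-3-hydroxy-6-oxo-3-(propan-2-yl)heptanal, via ozonide 2 (not isolated)
Conditions: O3, CH2Cl2, −78 °C; then Me2S, −78 → 23 °C
Reagents that add atoms: ozone, O=[O+][O-]
Why: Ozonolysis with reductive work-up cleaves the only C=C bond to the 1,6-keto aldehyde and leaves the tertiary carbinol stereocentre (the future C4) untouched.

**Step 2**
Reactants: 3 (3S)-3-hydroxy-6-oxo-3-(propan-2-yl)heptanal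
Product: 4 (5R)-5-hydroxy-2-methyl-5-(propan-2-yl)cyclopent-1-ene-1-carbaldehyde
Conditions: piperidine (0.2 equiv), AcOH (0.2 equiv), 4 Å MS, toluene, 40 °C
Reagents that add atoms: none
Why: Amine-catalysed intramolecular aldol condensation (the aldehyde enamine closes 5-exo onto the methyl ketone, then dehydrates) gives the cyclopentene carbaldehyde, a net six-to-five ring contraction that does not touch the stereocentre.

**Step 3**
Reactants: 4 (5R)-5-hydroxy-2-methyl-5-(propan-2-yl)cyclopent-1-ene-1-carbaldehyde; 5 1,1-diethoxy-3-methylbut-2-ene (3-methylbut-2-enal diethyl acetal)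
Product: 9 (1R,2R,5R)-2-[(1E)-1-ethoxy-3-methylbuta-1,3-dien-1-yl]-5-hydroxy-2-methyl-5-(propan-2-yl)cyclopentane-1-carbaldehyde, via dienylpotassium 6 (not isolated), via dienylmagnesium bromide 7 (not isolated), via silyl enol ether 8 (not isolated)
Conditions: 5 (2.4 equiv), n-BuLi/KOt-Bu (4.8 equiv each), THF, −95 → −60 °C; MgBr2·OEt2 (2.5 equiv); then CuBr·SMe2 (0.1 equiv), HMPA, TMSCl, 4, −78 → −40 °C; AcOH/NaOAc buffer (pH 5), THF–H2O, 0 °C; Et3N (0.2 equiv), CH2Cl2, 23 °C
Reagents that add atoms: potassium tert-butoxide, CC(C)(C)[O-].[K+] (K in 6 only); magnesium bromide diethyl etherate, Br[Mg]Br.CCOCC (Mg and Br in 7 and 8 only); chlorotrimethylsilane, C[Si](C)(C)Cl (silyl group in 8 only, lost in the work-up)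
Why: Chlorosilane-accelerated copper-catalysed conjugate addition of the alkoxydienyl Grignard reagent (made by 1,4-elimination and α-metalation of the acetal, the first equivalent being spent on the O–H) builds the C1 quaternary centre with the nucleophile entering anti to the isopropyl group and syn to the magnesium alkoxide, and C5 is then set by amine equilibration, the formyl group settling trans to isopropyl and methyl and hydrogen-bonded to the 4-OH.

**Step 4**
Reactants: 9 (1R,2R,5R)-2-[(1E)-1-ethoxy-3-methylbuta-1,3-dien-1-yl]-5-hydroxy-2-methyl-5-(propan-2-yl)cyclopentane-1-carbaldehyde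
Product: 11 (1R,4R,5S,6R)-4,6-dihydroxydauc-8-en-10-one (cis-fused; may sit partly as its 6,10-hemiketal), via bridged ketal 10 (not isolated)
Conditions: MgBr2·OEt2 (3 equiv), 2,6-di-tert-butyl-4-methylpyridine (0.2 equiv), CH2Cl2 (0.005 M), −20 → 23 °C; then 1 M HCl, THF, 0 °C
Reagents that add atoms: water, O
Why: Chelation-controlled intramolecular vinylogous Mukaiyama aldol addition (a 7-enolendo closure at the γ-carbon, whereas α-attack would be a disfavoured 5-enolendo closure) forms C6–C7 and the seven-membered ring, the O4–Mg–O6 chelate holding the 5,6-cis aldehyde so that the tethered diene attacks from the C1 side to give 6R, after which the oxocarbenium ion is caught transannularly as the ketal with the cyclopentane exo and mild acid releases the enone.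

**Step 5**
Reactants: 11 (1R,4R,5S,6R)-4,6-dihydroxydauc-8-en-10-one; 12 4-[(tert-butyldimethylsilyl)oxy]benzaldehyde
Product: 13 (1R,4R,5S,6R,10R)-4,10-dihydroxydauc-8-en-6-yl 4-[(tert-butyldimethylsilyl)oxy]benzoate
Conditions: 12 (6 equiv), SmI2 (0.3 equiv, premixed with 12), THF, −10 °C
Reagents that add atoms: none
Why: Proposed new method: a transannular (1,4) variant of the Evans–Tishchenko reduction, which is established for β-hydroxy ketones, in which the trivalent samarium hemiacetal alkoxide formed from O6 and the aldehyde passes its hydride to C10 on the β-face (the same proximity that lets O6 bridge to C10 in 10), giving the 10α-alcohol (10R) and leaving the aroyl group on O6, so that reduction and regioselective esterification happen in one operation.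

**Step 6**
Reactants: 13 (1R,4R,5S,6R,10R)-4,10-dihydroxydauc-8-en-6-yl 4-[(tert-butyldimethylsilyl)oxy]benzoate; 14 tigloyl chloride [(2E)-2-methylbut-2-enoyl chloride]
Product: 15 (1R,4R,5S,6R,10R)-6-{4-[(tert-butyldimethylsilyl)oxy]benzoyloxy}-4-hydroxydauc-8-en-10-yl (2E)-2-methylbut-2-enoate
Conditions: 14 (3 equiv), DMAP (0.3 equiv), pyridine, 0 → 45 °C
Reagents that add atoms: none
Why: DMAP-catalysed acylation of the secondary allylic alcohol with the geometrically stable (E)-acid chloride proceeds with retention at C10, while the tertiary 4-OH is too hindered to react.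

**Step 7**
Reactants: 15 (1R,4R,5S,6R,10R)-6-{4-[(tert-butyldimethylsilyl)oxy]benzoyloxy}-4-hydroxydauc-8-en-10-yl (2E)-2-methylbut-2-enoate
Product: 16 (1R,4R,5S,6R,10R)-4-hydroxy-6-(4-hydroxybenzoyloxy)dauc-8-en-10-yl (2E)-2-methylbut-2-enoate (target)
Conditions: TBAF, AcOH (1:1), THF, 0 °C
Reagents that add atoms: none
Why: Buffered fluoride desilylation cleaves the aryl silyl ether selectively and leaves both esters, the allylic C–O bond and the tertiary alcohol alone.

**Compound list**
1 | (S)-(+)-terpinen-4-ol, (1S)-4-methyl-1-(propan-2-yl)cyclohex-3-en-1-ol | CC1=CC[C@](O)(C(C)C)CC1 | starting material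
2 | ozonide (1,2,4-trioxolane) of 1 | CC12CC[C@@](O)(C(C)C)CC(OO1)O2 | intermediate
3 | (3S)-3-hydroxy-6-oxo-3-(propan-2-yl)heptanal | CC(=O)CC[C@@](O)(C(C)C)CC=O | intermediate
4 | (5R)-5-hydroxy-2-methyl-5-(propan-2-yl)cyclopent-1-ene-1-carbaldehyde | CC1=C(C=O)[C@](O)(C(C)C)CC1 | intermediate
5 | 1,1-diethoxy-3-methylbut-2-ene | CCOC(OCC)C=C(C)C | starting material
6 | (1-ethoxy-3-methylbuta-1,3-dien-1-yl)potassium, metal cis to C3 | [K]/C(OCC)=C\C(C)=C | intermediate
7 | (1-ethoxy-3-methylbuta-1,3-dien-1-yl)magnesium bromide, metal cis to C3 | Br[Mg]/C(OCC)=C\C(C)=C | intermediate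
8 | C6 trimethylsilyl enol ether of 9 with O4 as bromomagnesium alkoxide | C[Si](C)(C)OC=C1[C@](C)(/C(OCC)=C\C(C)=C)CC[C@@]1(O[Mg]Br)C(C)C | intermediate
9 | (1R,2R,5R)-2-[(1E)-1-ethoxy-3-methylbuta-1,3-dien-1-yl]-5-hydroxy-2-methyl-5-(propan-2-yl)cyclopentane-1-carbaldehyde | O=C[C@@H]1[C@](C)(/C(OCC)=C\C(C)=C)CC[C@@]1(O)C(C)C | intermediate
10 | (1R,4R,5S,6R,10S)-10-ethoxy-6,10-epoxydauc-8-en-4-ol (oxygen bridge on the β-face) | CCO[C@]13C=C(C)C[C@@H](O3)[C@@H]2[C@@]1(C)CC[C@@]2(O)C(C)C | intermediate
11 | (1R,4R,5S,6R)-4,6-dihydroxydauc-8-en-10-one | O=C1C=C(C)C[C@@H](O)[C@@H]2[C@@]1(C)CC[C@@]2(O)C(C)C | intermediate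
12 | 4-[(tert-butyldimethylsilyl)oxy]benzaldehyde | CC(C)(C)[Si](C)(C)Oc1ccc(C=O)cc1 | starting material
13 | (1R,4R,5S,6R,10R)-4,10-dihydroxydauc-8-en-6-yl 4-[(tert-butyldimethylsilyl)oxy]benzoate | O[C@@H]1C=C(C)C[C@@H](OC(=O)c2ccc(O[Si](C)(C)C(C)(C)C)cc2)[C@@H]2[C@@]1(C)CC[C@@]2(O)C(C)C | intermediate
14 | tigloyl chloride, (2E)-2-methylbut-2-enoyl chloride | C/C=C(\C)C(Cl)=O | starting material
15 | (1R,4R,5S,6R,10R)-6-{4-[(tert-butyldimethylsilyl)oxy]benzoyloxy}-4-hydroxydauc-8-en-10-yl (2E)-2-methylbut-2-enoate | C/C=C(\C)C(=O)O[C@@H]1C=C(C)C[C@@H](OC(=O)c2ccc(O[Si](C)(C)C(C)(C)C)cc2)[C@@H]2[C@@]1(C)CC[C@@]2(O)C(C)C | intermediate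
16 | (1R,4R,5S,6R,10R)-4-hydroxy-6-(4-hydroxybenzoyloxy)dauc-8-en-10-yl (2E)-2-methylbut-2-enoate | C/C=C(\C)C(=O)O[C@@H]1C=C(C)C[C@@H](OC(=O)c2ccc(O)cc2)[C@@H]2[C@@]1(C)CC[C@@]2(O)C(C)C | target

**Step count and risks**
Total step count: 7. Longest linear sequence: 7 steps (1 → 16).

The three steps most likely to fail:

Step 3. The base may metalate the allylic 3-methyl group of the dienyl ether instead of the α-vinyl position, and a 1-substituted vinyl nucleophile must form a quaternary centre on a hindered enal. The fallback sets out from 4 and comes back at 11. It uses the parent reagent from commercial crotonaldehyde diethyl acetal (same n-BuLi/KOt-Bu elimination–metalation, no competing allylic C–H) under the conditions of step 3 to give (1R,2R,5R)-2-[(1E)-1-ethoxybuta-1,3-dien-1-yl]-5-hydroxy-2-methyl-5-(propan-2-yl)cyclopentane-1-carbaldehyde F1. Cyclisation and hydrolysis as in step 4 give the 8-demethyl analogue of 11 F2. The methyl group is then brought in afterwards: Me2CuLi with TMSCl and Et3N gives the 8-methyl C9=C10 trimethylsilyl enol ether carrying 4-O- and 6-O-trimethylsilyl groups F3, Saegusa–Ito dehydrogenation with Pd(OAc)2 in MeCN gives the 4,6-bis-O-trimethylsilyl ether of 11 F4, and acidic work-up returns 11.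

Step 4. The ring closure may be slow, may go through the α-carbon to a diquinane, may suffer acid-promoted E/Z scrambling of the enol ether, or may take the C5 epimer to a trans-fused product. The fallback sets out from 9 and comes back at 11. The dienol ether is hydrolysed and conjugated (oxalic acid, wet THF; then catalytic DBU) to (1R,2R,5R)-5-hydroxy-2-methyl-2-(3-methylbut-2-enoyl)-5-(propan-2-yl)cyclopentane-1-carbaldehyde F5. The ring is then closed by an aluminium-templated vinylogous aldol reaction: Al(OC6H3-2,6-Ph2)3 complexes both carbonyl groups, holds the enone s-trans (C1 cis to C8, the geometry the seven-membered ring needs) and shields the α-carbon, so that LiTMP removes a γ-proton and γ-attack on the complexed aldehyde gives 11 directly.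

Step 5. The transannular hydride transfer is without direct precedent, and retro-vinylogous-aldol opening or simple Tishchenko dimerisation of 12 could compete. The fallback sets out from 11 and comes back at 13. Hydroxyl-directed reduction with Me4NBH(OAc)3 (AcOH/MeCN, −30 °C; intramolecular delivery from the O6-bound borohydride to the β-face of C10) gives (1R,4R,5S,6R,10R)-dauc-8-ene-4,6,10-triol F6. Pinnick oxidation of 12 (NaClO2, NaH2PO4, 2-methylbut-2-ene) gives 4-[(tert-butyldimethylsilyl)oxy]benzoic acid F7. Steglich esterification (DCC, DMAP, −20 °C) at the less hindered 6-OH (the 10-OH is neopentylic, the 4-OH tertiary) returns 13.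

**Further compounds**
F1 | step 3 | (1R,2R,5R)-2-[(1E)-1-ethoxybuta-1,3-dien-1-yl]-5-hydroxy-2-methyl-5-(propan-2-yl)cyclopentane-1-carbaldehyde | O=C[C@@H]1[C@](C)(/C(OCC)=C\C=C)CC[C@@]1(O)C(C)C
F2 | step 3 | 8-demethyl analogue of 11 | O=C1C=CC[C@@H](O)[C@@H]2[C@@]1(C)CC[C@@]2(O)C(C)C
F3 | step 3 | 8-methyl C9=C10 trimethylsilyl enol ether carrying 4-O- and 6-O-trimethylsilyl groups | C[Si](C)(C)OC1=CC(C)C[C@@H](O[Si](C)(C)C)[C@@H]2[C@@]1(C)CC[C@@]2(O[Si](C)(C)C)C(C)C
F4 | step 3 | 4,6-bis-O-trimethylsilyl ether of 11 | O=C1C=C(C)C[C@@H](O[Si](C)(C)C)[C@@H]2[C@@]1(C)CC[C@@]2(O[Si](C)(C)C)C(C)C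
F5 | step 4 | (1R,2R,5R)-5-hydroxy-2-methyl-2-(3-methylbut-2-enoyl)-5-(propan-2-yl)cyclopentane-1-carbaldehyde | O=C[C@@H]1[C@](C)(C(=O)C=C(C)C)CC[C@@]1(O)C(C)C
F6 | step 5 | (1R,4R,5S,6R,10R)-dauc-8-ene-4,6,10-triol | O[C@@H]1C=C(C)C[C@@H](O)[C@@H]2[C@@]1(C)CC[C@@]2(O)C(C)C
F7 | step 5 | 4-[(tert-butyldimethylsilyl)oxy]benzoic acid | CC(C)(C)[Si](C)(C)Oc1ccc(C(=O)O)cc1
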